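What I had to say for each set-up was how much of what reached complex with two exchanged or beyond was still that complex at the end or outlet, so I followed one molecule of it.

| flask | starting complex | incoming ligand | remark | time |
|---|---|---|---|---|
| ash | 0.061 M | 1.8 equiv | run made earlier |  |
| alder | 0.061 M | 0.90 equiv | run made earlier |  |
| elm | 0.061 M | 1.4 equiv | run made earlier |  |
| larch | 0.12 M | 1.8 equiv | run made earlier |  |
| Thursday's | 0.061 M | 1.80 equiv | a closed flask charged with all of it at once and left for 30 min | 30 min |
| Friday's | 0.061 M | 1.80 equiv (fed, over 30.0 min) | a stirred flask in which incoming ligand is dosed at a steady rate over 30.0 min without added volume, worked up at 30 min | 30 min |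
| Wednesday's | 0.061 M (fed, over 30.0 min) | 1.80 equiv | a stirred flask in which starting complex is dosed at a steady rate over 30.0 min without added volume, worked up at 30 min | 30 min |
| Sunday's | 0.061 M | 1.80 equiv | a single well-mixed tank run continuously and read at steady state, 30 min in it on average |  |

| run | time / min | complex with two exchanged / % | complex with three exchanged / % | complex with four exchanged / % |
|---|---|---|---|---|
| ash | 1.33 | 0 | 0.4 | 0 |
| ash | 2.50 | 0.2 | 0 | 1.1 |
| ash | 5.00 | 1.1 | 0 | 1.1 |
| ash | 10.0 | 1.8 | 0.8 | 0 |
| ash | 20.0 | 4.8 | 1.7 | 0 |
| alder | 2.50 | 0.1 | 0.3 | 0.4 |
| alder | 5.00 | 0.6 | 1.4 | 0.1 |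
| alder | 8.00 | 0.8 | 0.5 | 0.1 |
| alder | 15.0 | 1.1 | 0 | 0 |
| alder | 30.0 | 2.0 | 1.0 | 0.1 |
| elm | 2.50 | 0.6 | 0.6 | 0 |
| elm | 8.00 | 0.3 | 0 | 0 |
| elm | 15.0 | 1.8 | 0 | 0 |
| elm | 20.0 | 1.0 | 0.6 | 0 |
| elm | 30.0 | 3.2 | 0.7 | 0 |
| larch | 6.00 | 1.9 | 0 | 0 |
| larch | 12.0 | 3.9 | 1.6 | 0 |
| larch | 20.0 | 7.4 | 3.5 | 0.4 |
| larch | 25.0 | 9.5 | 4.9 | 1.4 |
| larch | 30.0 | 8.8 | 6.4 | 0.2 |

(standard deviation of a reading: 0.5 percentage points)

1. order of the set-ups by the share of complex with two exchanged in all that became complex with two exchanged or complex with three exchanged or complex with four exchanged or over-reaction product, at the outlet or at the end, highest first (Thursday's / Friday's / Wednesday's / Sunday's)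
2. share of complex with two exchanged in all that became complex with two exchanged or complex with three exchanged or complex with four exchanged or over-reaction product, at the outlet or at the end, Thursday's
3. share of complex with two exchanged in all that became complex with two exchanged or complex with three exchanged or complex with four exchanged or over-reaction product, at the outlet or at the end, Friday's
4. share of complex with two exchanged in all that became complex with two exchanged or complex with three exchanged or complex with four exchanged or over-reaction product, at the outlet or at the end, Wednesday's
5. share of complex with two exchanged in all that became complex with two exchanged or complex with three exchanged or complex with four exchanged or over-reaction product, at the outlet or at the end, Sunday's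

- the stated concentrations are those of everything mixed, before any reaction; amounts are the same in each set-up
- the feed brings no volume worth counting
- the earlier runs were made in a closed, stirred flask

I first let that molecule, at each moment, either stay or take up incoming ligand. In the ash run at 20.0 min I read 1.7% of complex with three exchanged, made from a content of complex with two exchanged that I took as climbing in a straight line to 4.8%. That gave a pseudo-first-order loss of 0.0354 /min. Over 30 min it made 1.06, the wear number, loss rate times time held.

Two extremes of Thursday's flask were easy. Had every molecule formed at the first moment, 34.6% would have survived; had every one formed at the last moment, 100% would have. Steady formation lies between them, and averaging survival over the ages gave me 61.6%. Sunday's tank, with its spread of ages, gave me 48.5%. Friday's ligand came late and Wednesday's complex came late, so I put both above Thursday's. Over-reaction product had no readings and any loss to it adds wear, so I held my figures as high ones.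

The forecast ran Friday's > Wednesday's > Thursday's > Sunday's, with 70%, 82%, 78% and 56% in the order Thursday's, Friday's, Wednesday's, Sunday's, holding that “Four-exchanged and over-reaction products are minor”. My Thursday's figure of 61.6% stood lower than the forecast's.

The flasks gave 47.2% on Thursday's, 65.3% on Friday's, 57.3% on Wednesday's and 30.7% on Sunday's, in the order Friday's > Wednesday's > Thursday's > Sunday's.

    starting complex + incoming ligand → leaving ligand + complex with one exchanged (k = 0.00240 /M/s)
    complex with one exchanged + incoming ligand → leaving ligand + complex with two exchanged (k = 0.00460 /M/s)
    complex with two exchanged + incoming ligand → leaving ligand + complex with three exchanged (k = 0.00490 /M/s)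
    complex with three exchanged + incoming ligand → leaving ligand + complex with four exchanged (k = 8.10 × 10⁻⁴ /M/s)
    complex with two exchanged → over-reaction product (k = 8.40 × 10⁻⁴ /s)
    2 starting complex → homo dimer (k = 1.80 × 10⁻⁵ /M/s)

At 30.0 min Thursday's flask held 3.81% of over-reaction product, twice its 1.92% of complex with three exchanged. Scaled by 0.5 for a steady dose, the wear number came to 0.530 on Friday's; scaled also by the ligand charge, it came to 1.33 for the flask like Friday's with 4.50 equiv. Complex with three and four exchanged over over-reaction product went from 0.464 on Friday's to 1.13 there, and that flask's share stood at 52.3%.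

(The numbers in the tables are calculated for an exercise; noise was put on by code.)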